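Stephaflavone B is disconnected through ring A of unit 2 (the C6-linked flavone), not at the hindered inter-flavone bond. That ring carries C5 hydroxyl, C6 aryl, C7 methoxy and C8 hydrogen, exactly the pattern a vinylketene and an aryl methoxyalkyne deliver. A 4-pyranon-2-yl diazoketone (ring C of unit 2, already bearing the 4-methoxyphenyl group) is photolysed with a 3-(methoxyethynyl)flavone (unit 1, joined through C3). Wolff shift, [2+2] addition, cyclobutenone opening and six-electron closure onto pyranone C3 build ring A in one operation, forming C8–C8a, C5–C6, C7–C8 and C4a–C5 and giving the C5 phenol and C7 methyl ether in their final, distinct forms. One BCl3 step then unmasks unit 1.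

Key step: step 7

Assumption: the target SMILES defines no axial configuration, so the tetra-ortho-substituted C3(unit 1)–C6(unit 2) axis formed in step 7 is taken as racemic and no atroposelection is attempted. Unit 1 is the flavone linked through C3, unit 2 the flavone linked through C6.

**Step 1**
Reactants: 1 1-(benzyloxy)-4-ethynylbenzene; 2 2,4,6-trimethoxybenzaldehyde
Product: 4 rac-3-[4-(benzyloxy)phenyl]-1-(2,4,6-trimethoxyphenyl)prop-2-yn-1-ol, via lithium arylacetylide 3 (not isolated)
Conditions: n-BuLi, THF, −78 °C; then 2, −78 to 0 °C; neutral aqueous work-up, crude product used directly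
Reagents that add atoms: none
Why: 1,2-addition of a lithium acetylide to an aromatic aldehyde; the carbinol stereocentre forms as a racemate and is removed in step 2, and the acid-labile, strongly donor-substituted alcohol is not chromatographed.

**Step 2**
Reactants: 4 rac-3-[4-(benzyloxy)phenyl]-1-(2,4,6-trimethoxyphenyl)prop-2-yn-1-ol
Product: 5 3-[4-(benzyloxy)phenyl]-1-(2,4,6-trimethoxyphenyl)prop-2-yn-1-one
Conditions: MnO2 (activated, excess), CH2Cl2, 20 °C
Reagents that add atoms: none
Why: MnO2 oxidation of a benzylic and propargylic alcohol is mild and neutral, leaves the ethers and the alkyne untouched, and erases the only stereocentre.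

**Step 3**
Reactants: 5 3-[4-(benzyloxy)phenyl]-1-(2,4,6-trimethoxyphenyl)prop-2-yn-1-one
Product: 6 2-[4-(benzyloxy)phenyl]-3-iodo-5,7-dimethoxy-4H-chromen-4-one
Conditions: ICl (1.1 equiv), CH2Cl2, −78 °C; aq Na2S2O3
Reagents that add atoms: iodine monochloride, ClI
Why: Electrophilic iodocyclisation of an ortho-methoxyaryl ynone, in which iodonium activation of the alkyne, 6-endo-dig attack of a methoxy oxygen and loss of the oxonium methyl as MeCl give the 3-iodochromone; low temperature and near-stoichiometric ICl should hold back iodination of the electron-rich rings.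

**Step 4**
Reactants: 6 2-[4-(benzyloxy)phenyl]-3-iodo-5,7-dimethoxy-4H-chromen-4-one; 7 chloroacetaldehyde dimethyl acetal (2-chloro-1,1-dimethoxyethane)
Product: 10 2-[4-(benzyloxy)phenyl]-5,7-dimethoxy-3-(methoxyethynyl)-4H-chromen-4-one, via lithium methoxyacetylide 8 (not isolated), via methoxyethynylzinc chloride 9 (not isolated)
Conditions: 7, LiNEt2 (3.1 equiv, from Et2NH and n-BuLi), THF, 0 °C; ZnCl2, THF, 0 °C; then 6, Pd(PPh3)4 (5 mol %), THF, 20 °C; chromatography on Et3N-deactivated silica, product used promptly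
Reagents that add atoms: none
Why: Double elimination of the chloroacetal (loss of MeOH and HCl) gives lithium methoxyacetylide, transmetalation to zinc tempers its basicity, and Negishi coupling at the reactive C3–I bond installs the ynol ether, as established for alkoxyethynylzinc chlorides and aryl iodides.

**Step 5**
Reactants: 11 1-(4-methoxyphenyl)butane-1,3-dione
Product: 14 6-(4-methoxyphenyl)-4-oxo-4H-pyran-2-carboxylic acid, via triketo ester 12 (not isolated), via ethyl pyranonecarboxylate 13 (not isolated)
Conditions: NaOEt (2.5 equiv), (CO2Et)2, EtOH, 0 to 78 °C; then conc. HCl, AcOH/H2O, 100 °C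
Reagents that add atoms: diethyl oxalate, CCOC(=O)C(=O)OCC; water, O
Why: Crossed Claisen condensation at the terminal methyl of the 1,3-diketone (driven by enolate formation of the product), then acid-mediated cyclodehydration to the 4-pyranone and ester hydrolysis in the same pot, the sequence used classically for chelidonic and comanic acids.

**Step 6**
Reactants: 14 6-(4-methoxyphenyl)-4-oxo-4H-pyran-2-carboxylic acid
Product: 16 2-diazo-1-[6-(4-methoxyphenyl)-4-oxo-4H-pyran-2-yl]ethan-1-one, via acid chloride 15 (not isolated)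
Conditions: (COCl)2, DMF (cat.), CH2Cl2, 0 to 20 °C, evaporate; CH2N2 (1.3 equiv), Et3N (1.5 equiv), THF/Et2O, −10 to 0 °C
Reagents that add atoms: diazomethane, C=[N+]=[N-]
Why: Acylation of diazomethane by an acid chloride without α-hydrogens (first stage of the Arndt–Eistert sequence), with Et3N taking up the HCl so that only a slight excess of CH2N2 is exposed to the pyranone C2=C3 bond.

**Step 7**
Reactants: 16 2-diazo-1-[6-(4-methoxyphenyl)-4-oxo-4H-pyran-2-yl]ethan-1-one; 10 2-[4-(benzyloxy)phenyl]-5,7-dimethoxy-3-(methoxyethynyl)-4H-chromen-4-one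
Product: 21 2-[4-(benzyloxy)phenyl]-3-[5-hydroxy-7-methoxy-2-(4-methoxyphenyl)-4-oxo-4H-chromen-6-yl]-5,7-dimethoxy-4H-chromen-4-one, via pyranonylketene 17 (not isolated), via cyclobutenone 18 (not isolated), via dienylketene 19 (not isolated), via cyclohexadienone 20 (not isolated)
Conditions: 16 (1.5 equiv, slow addition), 10, hν (405–440 nm LED), degassed CH2Cl2, 20 °C; then PhMe, 90 °C
Reagents that add atoms: none
Why: Excitation of the diazoketone expels N2 and the pyranonyl group migrates (Wolff rearrangement) to give ketene 17, which the electron-rich ynol ether 10 captures in a [2+2] cycloaddition to cyclobutenone 18; on heating, 18 opens in a reversible conrotatory four-electron process to dienylketene 19, which closes by six-electron electrocyclization onto pyranone C3 to dienone 20, and enolisation aromatises this to phenol 21, hydrogen-bonded to the C4 carbonyl. The closest known reaction type is the Danheiser benzannulation in its diazoketone form, established for unsaturated and heteroaryl diazoketones with alkoxyalkynes. The one new ring, ring A of unit 2, is closed by the thermal disrotatory 6π electrocyclization that forms C4a–C5, the four-membered ring of 18 being transient. No stereocentre persists, because the sp3 centres of 18 and 20 are erased on aromatisation and the new biaryl axis forms as a racemate, uncrowded until the ring exists since the inter-unit bond starts as an sp–sp2 bond. Regiocontrol in the [2+2] step comes from the polarisation of the ynol ether, whose carbon β to the methoxy oxygen (the one bearing unit 1) bonds to the ketene carbonyl carbon, so that unit 1 lands between C5–OH and C7–OMe; only the isomer of 19 with the pyranonyl group turned inward can cyclise, and the other returns to 18. Closure onto the pyranone C2=C3 bond is expected to win over closure through ring B of unit 1 because it costs far less aromaticity, and the long-wavelength light is absorbed essentially by the diazoketone alone, sparing the flavone and pyranone chromophores.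

**Step 8**
Reactants: 21 2-[4-(benzyloxy)phenyl]-3-[5-hydroxy-7-methoxy-2-(4-methoxyphenyl)-4-oxo-4H-chromen-6-yl]-5,7-dimethoxy-4H-chromen-4-one
Product: 22 stephaflavone B
Conditions: BCl3 (8 equiv), C6HMe5 (3 equiv), CH2Cl2, −78 to 0 °C; H2O quench
Reagents that add atoms: none
Why: Chelation-controlled Lewis-acid dealkylation, in which BCl3 cleaves the benzyl ether at low temperature (cation trapped by pentamethylbenzene) and, on warming, the C5 methyl ether of unit 1 through a six-membered boron chelate with the C4 carbonyl, while the non-chelated C7 methyl ethers of both units and the 4'-methyl ether of unit 2 should remain.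

**Compound list**
1 | 1-(benzyloxy)-4-ethynylbenzene | C#Cc1ccc(OCc2ccccc2)cc1 | starting material
2 | 2,4,6-trimethoxybenzaldehyde | COc1cc(OC)c(C=O)c(OC)c1 | starting material
3 | lithium [4-(benzyloxy)phenyl]acetylide | [Li]C#Cc1ccc(OCc2ccccc2)cc1 | intermediate
4 | rac-3-[4-(benzyloxy)phenyl]-1-(2,4,6-trimethoxyphenyl)prop-2-yn-1-ol (racemate) | COc1cc(OC)c(C(O)C#Cc2ccc(OCc3ccccc3)cc2)c(OC)c1 | intermediate
5 | 3-[4-(benzyloxy)phenyl]-1-(2,4,6-trimethoxyphenyl)prop-2-yn-1-one | COc1cc(OC)c(C(=O)C#Cc2ccc(OCc3ccccc3)cc2)c(OC)c1 | intermediate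
6 | 2-[4-(benzyloxy)phenyl]-3-iodo-5,7-dimethoxy-4H-chromen-4-one | COc1cc(OC)c2c(=O)c(I)c(-c3ccc(OCc4ccccc4)cc3)oc2c1 | intermediate
7 | chloroacetaldehyde dimethyl acetal (2-chloro-1,1-dimethoxyethane) | COC(CCl)OC | starting material
8 | lithium methoxyacetylide | [Li]C#COC | intermediate
9 | (methoxyethynyl)zinc chloride | COC#C[Zn]Cl | intermediate
10 | 2-[4-(benzyloxy)phenyl]-5,7-dimethoxy-3-(methoxyethynyl)-4H-chromen-4-one | COC#Cc1c(-c2ccc(OCc3ccccc3)cc2)oc2cc(OC)cc(OC)c2c1=O | intermediate
11 | 1-(4-methoxyphenyl)butane-1,3-dione | COc1ccc(C(=O)CC(C)=O)cc1 | starting material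
12 | ethyl 6-(4-methoxyphenyl)-2,4,6-trioxohexanoate | CCOC(=O)C(=O)CC(=O)CC(=O)c1ccc(OC)cc1 | intermediate
13 | ethyl 6-(4-methoxyphenyl)-4-oxo-4H-pyran-2-carboxylate | CCOC(=O)c1cc(=O)cc(-c2ccc(OC)cc2)o1 | intermediate
14 | 6-(4-methoxyphenyl)-4-oxo-4H-pyran-2-carboxylic acid | OC(=O)c1cc(=O)cc(-c2ccc(OC)cc2)o1 | intermediate
15 | 6-(4-methoxyphenyl)-4-oxo-4H-pyran-2-carbonyl chloride | ClC(=O)c1cc(=O)cc(-c2ccc(OC)cc2)o1 | intermediate
16 | 2-diazo-1-[6-(4-methoxyphenyl)-4-oxo-4H-pyran-2-yl]ethan-1-one | [N-]=[N+]=CC(=O)c1cc(=O)cc(-c2ccc(OC)cc2)o1 | intermediate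
17 | [6-(4-methoxyphenyl)-4-oxo-4H-pyran-2-yl]ketene | O=C=Cc1cc(=O)cc(-c2ccc(OC)cc2)o1 | intermediate
18 | 2-{2-[4-(benzyloxy)phenyl]-5,7-dimethoxy-4-oxo-4H-chromen-3-yl}-3-methoxy-4-[6-(4-methoxyphenyl)-4-oxo-4H-pyran-2-yl]cyclobut-2-en-1-one (racemate) | COC1=C(c2c(-c3ccc(OCc4ccccc4)cc3)oc3cc(OC)cc(OC)c3c2=O)C(=O)C1c1cc(=O)cc(-c2ccc(OC)cc2)o1 | intermediate
19 | dienylketene: 2-{2-[4-(benzyloxy)phenyl]-5,7-dimethoxy-4-oxo-4H-chromen-3-yl}-3-methoxy-4-[6-(4-methoxyphenyl)-4-oxo-4H-pyran-2-yl]buta-1,3-dien-1-one, pyranonyl group cis to the ketene-bearing carbon across C3=C4 | O=C=C(c1c(-c2ccc(OCc3ccccc3)cc2)oc2cc(OC)cc(OC)c2c1=O)/C(OC)=C\c1cc(=O)cc(-c2ccc(OC)cc2)o1 | intermediate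
20 | 6-{2-[4-(benzyloxy)phenyl]-5,7-dimethoxy-4-oxo-4H-chromen-3-yl}-7-methoxy-2-(4-methoxyphenyl)-4aH-chromene-4,5-dione (racemate, keto tautomer of 21) | O=C1C(c3c(-c4ccc(OCc5ccccc5)cc4)oc4cc(OC)cc(OC)c4c3=O)=C(OC)C=C2OC(-c3ccc(OC)cc3)=CC(=O)C12 | intermediate
21 | 2-[4-(benzyloxy)phenyl]-3-[5-hydroxy-7-methoxy-2-(4-methoxyphenyl)-4-oxo-4H-chromen-6-yl]-5,7-dimethoxy-4H-chromen-4-one (axis racemic) | COc1ccc(-c2cc(=O)c3c(O)c(-c4c(-c5ccc(OCc6ccccc6)cc5)oc5cc(OC)cc(OC)c5c4=O)c(OC)cc3o2)cc1 | intermediate
22 | stephaflavone B, 5-hydroxy-3-[5-hydroxy-7-methoxy-2-(4-methoxyphenyl)-4-oxo-4H-chromen-6-yl]-2-(4-hydroxyphenyl)-7-methoxy-4H-chromen-4-one (no stereocentre, axis not assigned) | COc1ccc(-c2cc(=O)c3c(O)c(-c4c(-c5ccc(O)cc5)oc5cc(OC)cc(O)c5c4=O)c(OC)cc3o2)cc1 | target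

**Step count**
Total steps: 8. Longest linear sequence: 6 steps (1, 2, 3, 4, 7, 8); the diazoketone arm (steps 5 and 6) joins at step 7.

**Steps most likely to fail**

Step 7. The ketene may dimerise or be lost before the hindered ynol ether captures it. Residual light absorption by the pyranone or flavone chromophores may divert material into other photoreactions. A fallback that avoids light sets out from diazoketone 16: silver-catalysed Wolff rearrangement in water (PhCO2Ag, Et3N, dioxane/H2O) should give 2-[6-(4-methoxyphenyl)-4-oxo-4H-pyran-2-yl]acetic acid F1, and (COCl)2 with catalytic DMF converts this to 2-[6-(4-methoxyphenyl)-4-oxo-4H-pyran-2-yl]acetyl chloride F2. Slow addition of F2 to ynol ether 10 and Et3N in toluene at 20 °C generates ketene 17 by dehydrochlorination in the dark, the [2+2] adduct 18 forms as before, and heating at 90 °C leads on to biflavone 21, where the route is rejoined.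

Step 4. The ynol ether may be protonated or hydrated in the presence of the Lewis-acidic zinc salts during coupling and isolation. Residual amide or alkoxide may also add to the chromone. The fallback sets out from acetal 7 and iodide 6: lithium methoxyacetylide 8 is quenched with Bu3SnCl to give tributyl(methoxyethynyl)stannane F3, an isolable, distillable reagent. Stille coupling of F3 with 6 (Pd(PPh3)4, toluene, 70 °C, no base and no Lewis acid) then returns to ynol ether 10.

Step 6. Diazomethane may undergo dipolar cycloaddition to the acceptor-activated C2=C3 bond of the pyranone in competition with acylation. The fallback avoids diazomethane and sets out from acid chloride 15: coupling with MeMgBr under Fe(acac)3 catalysis (THF, −78 °C) gives 2-acetyl-6-(4-methoxyphenyl)-4H-pyran-4-one F4. Enolisation with LiHMDS and trapping with CF3CO2CH2CF3 (THF, −78 °C) gives 4,4,4-trifluoro-1-[6-(4-methoxyphenyl)-4-oxo-4H-pyran-2-yl]butane-1,3-dione F5, and detrifluoroacetylative diazo transfer (MsN3, Et3N, H2O, MeCN, 20 °C) returns to diazoketone 16.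

**Further compounds**
F1 | step 7 | 2-[6-(4-methoxyphenyl)-4-oxo-4H-pyran-2-yl]acetic acid | COc1ccc(-c2cc(=O)cc(CC(=O)O)o2)cc1
F2 | step 7 | 2-[6-(4-methoxyphenyl)-4-oxo-4H-pyran-2-yl]acetyl chloride | COc1ccc(-c2cc(=O)cc(CC(Cl)=O)o2)cc1
F3 | step 4 | tributyl(methoxyethynyl)stannane | CCCC[Sn](CCCC)(CCCC)C#COC
F4 | step 6 | 2-acetyl-6-(4-methoxyphenyl)-4H-pyran-4-one | CC(=O)c1cc(=O)cc(-c2ccc(OC)cc2)o1
F5 | step 6 | 4,4,4-trifluoro-1-[6-(4-methoxyphenyl)-4-oxo-4H-pyran-2-yl]butane-1,3-dione | O=C(CC(=O)C(F)(F)F)c1cc(=O)cc(-c2ccc(OC)cc2)o1
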